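## Structural features

The target is a flavonol: benzene ring A is fused through C4a–C8a to the 4-pyranone ring C, and the 3,4,5-trimethoxyphenyl ring B is joined to C2 by a single C–C bond. There is no stereocentre, so the problem is one of regiochemistry and oxidation pattern. Ring A carries oxygen at C5, C7 and C8 and hydrogen at C6. Ring C carries the enolic 3-OH next to the C4 carbonyl. Only the 3-OH and 5-OH, both hydrogen-bonded to C4=O, are free; the other five oxygen substituents are methyl ethers. The fragile parts are the electron-rich 3-hydroxy-4-pyranone enol (oxidised easily in base and air), the free peri phenol, and the 4'-methoxy group, which is flanked by two methoxy groups and is the non-chelated ether most exposed to Lewis acids. The real difficulty is the 5,7,8-trioxygenated ring A, which in a conventional flavone synthesis calls for a 2,3,4,6-tetraoxygenated acetophenone, together with the need to tell O5 from O7 and O8 and to bring in O3. The key step exploits the para relationship of O5 and O8 across ring A. These two oxygens can be the carbonyl groups of a 1,4-benzoquinone whose acyl-bearing carbon is C4a and whose neighbouring CH is C8a, so the enol oxygen of the side chain (the future O1) can add to C8a and close ring C.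

## Logic of the disconnections

10 ⇒ 9. A methyl group is put back on O5, so that every ring A oxygen is a methyl ether. The 5-hydroxyl must be masked while C3 is oxidised, and the peri position next to C4=O is the one place where a methyl ether can later be removed selectively. The gain is that ring A needs no differentiated protecting groups. The demand is that the forward demethylation touches one methoxy group of six and spares the flanked 4'-methoxy group.

9 ⇒ 7. The C3–O bond is cut. C3 is the nucleophilic carbon of the O1–C2=C3 enol ether unit, so an electrophilic oxygen donor can be added last. The gain is that 7 is a plain flavone, so the diketone behind it needs no substituent on its central carbon; an alkoxy group there would lower the enol content on which ring closure relies and would cost a step on the ketone side. The demand is that the oxidant attacks C2=C3 rather than the two electron-rich arenes and that intermediate 8 isomerises cleanly.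

7 ⇒ 6. The O5–CH3 and O8–CH3 bonds are cut. O8 leaves the ring closure as a phenol and has to be methylated anyway, and capping O5 in the same operation costs nothing. The gain is that the para-quinol is revealed. The demand is exhaustive alkylation, including the chelated 5-OH, with air kept out.

6 ⇒ 4 (through 5). The O1–C8a bond is cut and ring A is raised to the quinone level. In 4, C8a is an electrophilic quinone CH next to the acyl-bearing carbon, and the future O1 is the enol oxygen of the diketone. The gain is one ring and one skeletal bond, and the 5,7,8-pattern now derives from a 2,4,5-trioxygenated arene. The demand is addition at C3 of the quinone rather than C6, and ring closure faster than redox exchange between product and substrate.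

4 ⇒ 3. The two quinone carbonyl groups are traced back to the para pair of methoxy groups. A quinone would not survive enolate chemistry, so it is unveiled only after the carbon skeleton is complete. The gain is a stable, fully methylated diketone. The demand is an oxidant that selects the para-dimethoxy pair of ring A over ring B and over the enolised diketone, and leaves the third methoxy group in place.

3 ⇒ 1 + 2. The bond between the central carbon (future C3) and the carbonyl carbon bearing ring B (future C2) is cut. This is the bond a crossed Claisen condensation makes, with the nucleophile on the ring A methyl ketone and a non-enolisable ester as acceptor. The gain is two commercial, fully methylated arenes. The demand is more than two equivalents of base, because 3 is far more acidic than 1.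

## Other disconnections considered

Alternative 1: The cut is the C3–C4 bond of ring C.
- **Forward key step:** dialdehyde A1 has the ring A formyl group (future C4) ortho to an aryl–O–CH(Ar)–CHO unit (future O1, C2, C3). A triazolium-derived carbene would turn the aromatic formyl group into an acyl-anion equivalent, which adds to the aliphatic aldehyde and closes ring C as the racemic trans dihydroflavonol A2.
- **In favour:** the C3 oxygen arrives with the C–C bond, the conditions are mild and metal-free, and benzoin-type closures to chroman-4-ones are established for aldehyde–ketone pairs.
- **Against:** the carbene must choose the hindered, electron-rich aromatic aldehyde as donor although the aliphatic aldehyde is the more electrophilic; the wrong sense gives the regioisomeric ketol with the carbonyl at C3. The α-aryloxy-α-aryl aldehyde of A1 is acidic and prone to enolisation and loss of phenoxide. The two stereocentres created are destroyed again by the dehydrogenation to the flavonol, and the selective 5-O-demethylation is still needed.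
- **Comparison, structure:** A2 is ahead at C3 (oxygen already present, so no counterpart of step 5; here the alternative is better) but one oxidation level short at C2–C3. Ring A must come from a 2,3,4,6-tetraoxygenated salicylaldehyde, where the chosen plan uses a 2,4,5-trioxygenated ketone.
- **Comparison, mechanism:** as a reaction type the closure has firmer precedent than step 3 (better), but its aldehyde–aldehyde chemoselectivity is open, whereas step 3 has only one productive six-membered closure available.
- **Comparison, step economy:** A1 would need about five steps, and dehydrogenation plus demethylation two more: about eight against six.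

Alternative 2: The cut is the C4a–C5 bond, and with it the whole of ring A is taken apart.
- **Forward key step:** cyclobutenone A3 carries at C4 a methoxy group and the complete ring C pyranone, with ring B and a 3-benzyloxy group in place. Heating should open the four-membered ring to a dienylketene; six-electron electrocyclisation onto the pyranone double bond that becomes C4a=C8a forms C4a–C5, and enolisation gives the 5-hydroxyflavone A4.
- **In favour:** the ring A pattern is fixed by connectivity (ketene carbon to C5–OH, C4 methoxy to 8-OMe, C3 methoxy to 7-OMe, C2–H to C6–H). The donor methoxy group at C4 should rotate outward and so turn the pyranone inward, as the closure requires. No reagent or oxidant is used. A4 has the 5-OH free and O3 in place, so one hydrogenolysis would finish the synthesis.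
- **Against:** A3 is a demanding precursor. It needs a fully substituted pyranone metalated at its free α-position, regioselective addition to a squaric acid derivative, and O-methylation of a hindered tertiary cyclobutenol. The pyranone double bond is an electron-poor vinylogous ester, a less assured partner for the electrocyclisation than an arene or a simple alkene, and temperatures above 100 °C are needed.
- **Comparison, structure:** the end-game is better than in the chosen plan (one step after the key step, no selective demethylation, no late C3 oxidation).
- **Comparison, mechanism:** both key steps are redox-neutral isomerisations of their precursors (equal). The thermal cascade has closer precedent as a reaction type (better), but step 3 runs at room temperature on a much simpler substrate.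
- **Comparison, step economy:** about seven or eight steps to A3, so about nine in all against six, and no commercial building block maps onto A3 as directly as 1 and 2 map onto 4.

Alternative 3: The cut is the C2–C3 bond.
- **Forward key step:** enol acetate A5 is the 3,4,5-trimethoxybenzyl ether of a 2-hydroxyaryl methyl ketone enol acetate. DDQ would abstract hydride from the O–CH2–aryl carbon; the tethered enol acetate attacks the oxocarbenium ion through carbon, and loss of the acetyl group gives the racemic flavanone A6.
- **In favour:** two C–H bonds are coupled without prior functionalisation, A5 is made by routine O-benzylation and enol acetylation, and closures of this kind are established for benzylic and allylic alkyl ethers.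
- **Against:** the ether oxygen is a phenol oxygen whose lone pair is shared with ring A, and the 3,4,5-trimethoxyphenyl group stabilises a cation less well than a 4-methoxyphenyl group (its 4-methoxy group is twisted out of conjugation, the 3- and 5-methoxy groups are meta). Hydride abstraction should therefore be slow, and DDQ may attack the electron-rich ring A or the enol acetate instead. A6 is two oxidation levels below the flavonol, so a dehydrogenation is needed before the route merges with 7. Ring A again comes from a 2,3,4,6-tetraoxygenated acetophenone.
- **Comparison, structure:** A6 leads to 7 and then needs steps 5 and 6 unchanged, so no end-game step is saved; only steps 1 to 4 are replaced.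
- **Comparison, mechanism:** capture of an oxocarbenium ion by an enol derivative has nearer precedent than step 3 (better), but it needs a strong external oxidant next to two electron-rich arenes, whereas in step 3 the substrate carries its own oxidant.
- **Comparison, step economy:** O-alkylation, enol acetylation, cyclisation, dehydrogenation, then steps 5 and 6 make six steps, equal to the chosen plan. The difference lies in the cost of the ring A building block and the selectivity risk of the DDQ step.

Key step: step 3

Remark on the chemistry: 3 is drawn as the diketone although it should exist largely as the chelated enol; the two new carbonyl oxygens of 4 are assumed to come from water, the methoxy groups leaving as methanol.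

Remark on the structures: mapping quinone atoms C1, C2, C3, C4, C5, C6 of 4 onto C5, C4a, C8a, C8, C7, C6 of the flavone reproduces 6 and, after steps 4 to 6, the target; no structure needed correction.

## Route

Step 1
Reactants: 1 2',4',5'-trimethoxyacetophenone [1-(2,4,5-trimethoxyphenyl)ethan-1-one]; 2 methyl 3,4,5-trimethoxybenzoate
Product: 3 1-(2,4,5-trimethoxyphenyl)-3-(3,4,5-trimethoxyphenyl)propane-1,3-dione
Conditions: NaH (2.5 equiv), THF, 65 °C; then 1 M HCl, 0 °C
Reagents that add atoms: none
Why: Crossed Claisen condensation: the sodium enolate of methyl ketone 1 attacks the carbonyl group of the non-enolisable ester 2, and deprotonation of the acidic diketone by methoxide drives the equilibrium, which is why more than two equivalents of base are used.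

Step 2
Reactants: 3 1-(2,4,5-trimethoxyphenyl)-3-(3,4,5-trimethoxyphenyl)propane-1,3-dione
Product: 4 2-methoxy-5-[3-oxo-3-(3,4,5-trimethoxyphenyl)propanoyl]cyclohexa-2,5-diene-1,4-dione
Conditions: (NH4)2Ce(NO3)6 (2.2 equiv), MeCN/H2O 3:1, 0 °C, 10 min; extraction into CH2Cl2, used at once
Reagents that add atoms: water, O
Why: Oxidative demethylation of a para-dimethoxyarene: two one-electron oxidations of ring A with ipso attack of water at C2' and C5' expel two molecules of methanol and give the para-quinone, the 4'-methoxy group staying in place. Ring A (three donors, one para pair) should be oxidised before ring B, which has no para-dioxygen pair and is deactivated by its carbonyl group; low temperature, short contact and immediate extraction limit attack of tetravalent cerium on the enolised diketone.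

Step 3
Reactants: 4 2-methoxy-5-[3-oxo-3-(3,4,5-trimethoxyphenyl)propanoyl]cyclohexa-2,5-diene-1,4-dione
Product: 6 5,8-dihydroxy-7-methoxy-2-(3,4,5-trimethoxyphenyl)-4H-chromen-4-one, via dienone adduct 5 (not isolated)
Conditions: CF3CO2H (0.2 equiv), degassed CH2Cl2 (0.01 M), 0 → 23 °C, argon, dark
Reagents that add atoms: none
Why: Proposed new method: the acid equilibrates the chelated enol of 4 with its diketo form and rotamers and hydrogen-bonds the quinone C1 carbonyl and the neighbouring side-chain carbonyl, which polarises quinone C3 (the future C8a); the enol oxygen on the carbon bearing ring B then adds to C3 in an intramolecular oxa-Michael addition to give dienone 5, and a proton shift from C8a to O8 aromatises ring A to quinol 6. The quinone thus takes up the two electrons of the formally dehydrogenative O1–C8a bond, and no oxidant is needed. The closest known reaction types are conjugate additions of oxygen, sulfur and nitrogen nucleophiles to C3 of 2-acyl-1,4-benzoquinones and the cyclisation of hydroxyalkyl quinones to chromanols; the enol oxygen of a 1,3-diketone has not served as the nucleophile. Ring C closes in the 6-endo-trig mode, since both carbons of the attacked quinone C2=C3 bond lie in the new ring. The only stereocentre formed, C8a of 5, is transient and racemic and disappears on aromatisation, so nothing has to be controlled. The step needs site selectivity for C3 over C6 and for 1,4- over 1,2-addition: C3 is β to two carbonyl groups and is the only ring CH the enol oxygen can reach through a six-membered transition state, C6 is the electron-rich β-carbon of the methoxy enone and out of reach, and addition to the C1 carbonyl carbon gives only a reversible hemiketal. Acid in place of base, high dilution and exclusion of air are chosen so that reduction of 4 by 6 and intermolecular C-alkylation of the diketone by a second quinone stay slower than ring closure.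

Step 4
Reactants: 6 5,8-dihydroxy-7-methoxy-2-(3,4,5-trimethoxyphenyl)-4H-chromen-4-one
Product: 7 5,7,8-trimethoxy-2-(3,4,5-trimethoxyphenyl)-4H-chromen-4-one
Conditions: MeI (6 equiv), K2CO3 (5 equiv), DMF, 50 °C, argon
Reagents that add atoms: iodomethane, CI
Why: Williamson O-methylation of both phenoxides: the free 8-OH reacts readily, and the hydrogen-bonded 5-OH is brought to completion by the excess of reagent and gentle heating. Argon keeps the electron-rich quinol dianion from aerial oxidation to the 5,8-quinone.

Step 5
Reactants: 7 5,7,8-trimethoxy-2-(3,4,5-trimethoxyphenyl)-4H-chromen-4-one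
Product: 9 3-hydroxy-5,7,8-trimethoxy-2-(3,4,5-trimethoxyphenyl)-4H-chromen-4-one, via flavone 2,3-epoxide 8 (not isolated)
Conditions: dimethyldioxirane (3 equiv, acetone solution), CH2Cl2, 0 → 23 °C; evaporation; then TsOH·H2O (0.1 equiv), CH2Cl2, 23 °C
Reagents that add atoms: dimethyldioxirane, CC1(C)OO1
Why: Neutral electrophilic epoxidation of the C2=C3 bond gives the racemic cis-fused epoxide 8; acid opens it at C2 to the cation stabilised by O1 and ring B, and loss of H3 gives the 3-hydroxyflavone (epoxidation–isomerisation route to flavonols). The 5-O-methyl group keeps a free, oxidisable phenol away from the oxidant.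

Step 6
Reactants: 9 3-hydroxy-5,7,8-trimethoxy-2-(3,4,5-trimethoxyphenyl)-4H-chromen-4-one
Product: 10 3,5-dihydroxy-7,8-dimethoxy-2-(3,4,5-trimethoxyphenyl)-4H-chromen-4-one
Conditions: BCl3 (3 equiv), CH2Cl2, −78 → 0 °C; then H2O, 23 °C
Reagents that add atoms: none
Why: Chelation-controlled aryl methyl ether cleavage: boron held between the C4 carbonyl oxygen and the peri 5-methoxy oxygen activates only that methyl group towards attack by chloride. The other five methoxy groups have no neighbouring carbonyl group and should survive at or below 0 °C; one equivalent of BCl3 is taken up by the 3-OH.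

## Compound list

1 | 2',4',5'-trimethoxyacetophenone [1-(2,4,5-trimethoxyphenyl)ethan-1-one] | CC(=O)c1cc(OC)c(OC)cc1OC | starting material
2 | methyl 3,4,5-trimethoxybenzoate | COC(=O)c1cc(OC)c(OC)c(OC)c1 | starting material
3 | 1-(2,4,5-trimethoxyphenyl)-3-(3,4,5-trimethoxyphenyl)propane-1,3-dione | COc1cc(OC)c(cc1OC)C(=O)CC(=O)c1cc(OC)c(OC)c(OC)c1 | intermediate
4 | 2-methoxy-5-[3-oxo-3-(3,4,5-trimethoxyphenyl)propanoyl]cyclohexa-2,5-diene-1,4-dione | COC1=CC(=O)C(C(=O)CC(=O)c2cc(OC)c(OC)c(OC)c2)=CC1=O | intermediate
5 | 5-hydroxy-7-methoxy-2-(3,4,5-trimethoxyphenyl)-4H-chromene-4,8(8aH)-dione (racemic; one enantiomer drawn) | COC1=CC(O)=C2C(=O)C=C(c3cc(OC)c(OC)c(OC)c3)O[C@@H]2C1=O | intermediate (not isolated)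
6 | 5,8-dihydroxy-7-methoxy-2-(3,4,5-trimethoxyphenyl)-4H-chromen-4-one | COc1cc(-c2cc(=O)c3c(O)cc(OC)c(O)c3o2)cc(OC)c1OC | intermediate
7 | 5,7,8-trimethoxy-2-(3,4,5-trimethoxyphenyl)-4H-chromen-4-one | COc1cc(-c2cc(=O)c3c(OC)cc(OC)c(OC)c3o2)cc(OC)c1OC | intermediate
8 | 2,3-epoxy-5,7,8-trimethoxy-2-(3,4,5-trimethoxyphenyl)chroman-4-one (racemic, cis-fused; one enantiomer drawn) | COc1cc(cc(OC)c1OC)[C@]12O[C@H]1C(=O)c1c(OC)cc(OC)c(OC)c1O2 | intermediate (not isolated)
9 | 3-hydroxy-5,7,8-trimethoxy-2-(3,4,5-trimethoxyphenyl)-4H-chromen-4-one | COc1cc(-c2oc3c(OC)c(OC)cc(OC)c3c(=O)c2O)cc(OC)c1OC | intermediate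
10 | 3,5-dihydroxy-7,8-dimethoxy-2-(3,4,5-trimethoxyphenyl)-4H-chromen-4-one (3,5-dihydroxy-7,8,3',4',5'-pentamethoxyflavone) | COc1cc(-c2oc3c(OC)c(OC)cc(O)c3c(=O)c2O)cc(OC)c1OC | target

## Step count and least certain steps

Total: 6 steps. Longest linear sequence: 6 steps (1 → 3 → 4 → 6 → 7 → 9 → 10); 2 enters in step 1.

**Step 3 (key step).**
- **Risk:** electron and proton exchange between quinol 6 already formed and quinone 4 not yet cyclised is the most likely failure, because the acylquinone is the stronger oxidant. The hydroquinone of 4 so formed can close only in the ordinary dehydrative sense through its 2'-hydroxyl group, which leads into the isomeric 6,7-dioxygenated flavone series, and the over-oxidised flavone-5,8-quinone is lost to methylation. Intermolecular C-alkylation of the diketone by a second quinone is the other drain. A wash with aqueous Na2S2O4 would return any 5,8-quinone to 6 but cannot rescue uncyclised material.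
- **Fallback (known chemistry, gives up the quinone logic):** it sets out from 2 and returns at 7. Crossed Claisen condensation of 2 with the dianion of commercially obtainable 1-(2-hydroxy-3,4,6-trimethoxyphenyl)ethan-1-one F1 (NaH, THF, 65 °C) should give 1-(2-hydroxy-3,4,6-trimethoxyphenyl)-3-(3,4,5-trimethoxyphenyl)propane-1,3-dione F2. Its acid-catalysed cyclodehydration (H2SO4 cat., AcOH, 100 °C), the second stage of the Baker–Venkataraman flavone synthesis, gives 7, which continues with step 5.

**Step 2.**
- **Risk:** one-electron oxidation of the enolised diketone by tetravalent cerium (radical coupling or nitrate capture at the central carbon) may compete with oxidation of ring A. Ring closure may also begin in the acidic oxidising medium and be followed by over-oxidation of the quinol, which would consume oxidant meant for 3.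
- **Fallback:** it sets out from 3 and returns at 4. BCl3 (CH2Cl2, −78 → 0 °C) should remove only the methyl group ortho to the ring A carbonyl, by the chelation that step 6 also uses, and give 1-(2-hydroxy-4,5-dimethoxyphenyl)-3-(3,4,5-trimethoxyphenyl)propane-1,3-dione F3. PhI(OAc)2 in MeCN/H2O at 0 °C should then oxidise this para-methoxyphenol to 4 with loss of methanol, in a nearly neutral medium and without a one-electron metal oxidant.

**Step 5.**
- **Risk:** the C2=C3 bond is a vinylogous ester and is epoxidised slowly, so on long exposure the oxidant may hydroxylate the electron-rich rings A and B. Acid opening of 8 may also divert into ring contraction instead of proton loss.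
- **Fallback:** it sets out from 7 and returns at 9. LiN(iPr)2 (THF, −78 °C) deprotonates C3, B(OMe)3 traps the vinyl-lithium as dimethyl [5,7,8-trimethoxy-4-oxo-2-(3,4,5-trimethoxyphenyl)-4H-chromen-3-yl]boronate F4 (not isolated), and H2O2/AcOH oxidises the C–B bond to the C3–OH of 9. This swaps electrophilic oxygen transfer for C3 metalation, borylation and oxidation.

**Step 6.**
- **Risk:** loss of selectivity through further demethylation at the flanked 4'-methoxy group or within the vicinal 7,8-pair, or stalling because the boron bound to O3 and the C4 carbonyl hinders the chelate needed at O5.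
- **Fallback:** it sets out from 6 and returns at 10, and removes the last protecting group by hydrogenolysis instead of a Lewis acid.
  - MeI (1.1 equiv), K2CO3, acetone, 23 °C should methylate only the non-chelated 8-OH and give 5-hydroxy-7,8-dimethoxy-2-(3,4,5-trimethoxyphenyl)-4H-chromen-4-one F5.
  - BnBr, K2CO3, DMF, 80 °C gives 5-(benzyloxy)-7,8-dimethoxy-2-(3,4,5-trimethoxyphenyl)-4H-chromen-4-one F6.
  - Dimethyldioxirane and then TsOH, as in step 5, pass through the racemic 5-(benzyloxy)-2,3-epoxy-7,8-dimethoxy-2-(3,4,5-trimethoxyphenyl)chroman-4-one F7 (not isolated) to 5-(benzyloxy)-3-hydroxy-7,8-dimethoxy-2-(3,4,5-trimethoxyphenyl)-4H-chromen-4-one F8.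
  - H2, Pd/C, EtOAc, 23 °C removes the benzyl group and gives 10.

## Further compounds

F1 | step 3 | 1-(2-hydroxy-3,4,6-trimethoxyphenyl)ethan-1-one (bought) | CC(=O)c1c(O)c(OC)c(OC)cc1OC
F2 | step 3 | 1-(2-hydroxy-3,4,6-trimethoxyphenyl)-3-(3,4,5-trimethoxyphenyl)propane-1,3-dione | COc1cc(OC)c(C(=O)CC(=O)c2cc(OC)c(OC)c(OC)c2)c(O)c1OC
F3 | step 2 | 1-(2-hydroxy-4,5-dimethoxyphenyl)-3-(3,4,5-trimethoxyphenyl)propane-1,3-dione | COc1cc(O)c(cc1OC)C(=O)CC(=O)c1cc(OC)c(OC)c(OC)c1
F4 | step 5 | dimethyl [5,7,8-trimethoxy-4-oxo-2-(3,4,5-trimethoxyphenyl)-4H-chromen-3-yl]boronate | COB(OC)c1c(-c2cc(OC)c(OC)c(OC)c2)oc2c(OC)c(OC)cc(OC)c2c1=O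
F5 | step 6 | 5-hydroxy-7,8-dimethoxy-2-(3,4,5-trimethoxyphenyl)-4H-chromen-4-one | COc1cc(-c2cc(=O)c3c(O)cc(OC)c(OC)c3o2)cc(OC)c1OC
F6 | step 6 | 5-(benzyloxy)-7,8-dimethoxy-2-(3,4,5-trimethoxyphenyl)-4H-chromen-4-one | COc1cc(-c2cc(=O)c3c(OCc4ccccc4)cc(OC)c(OC)c3o2)cc(OC)c1OC
F7 | step 6 | 5-(benzyloxy)-2,3-epoxy-7,8-dimethoxy-2-(3,4,5-trimethoxyphenyl)chroman-4-one (racemic, cis-fused; one enantiomer drawn) | COc1cc(cc(OC)c1OC)[C@]12O[C@H]1C(=O)c1c(OCc3ccccc3)cc(OC)c(OC)c1O2
F8 | step 6 | 5-(benzyloxy)-3-hydroxy-7,8-dimethoxy-2-(3,4,5-trimethoxyphenyl)-4H-chromen-4-one | COc1cc(-c2oc3c(OC)c(OC)cc(OCc4ccccc4)c3c(=O)c2O)cc(OC)c1OC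
A1 | alternative 1 | 3,4,6-trimethoxy-2-[2-oxo-1-(3,4,5-trimethoxyphenyl)ethoxy]benzaldehyde (racemic; one enantiomer drawn) | O=Cc1c(OC)cc(OC)c(OC)c1O[C@H](C=O)c1cc(OC)c(OC)c(OC)c1
A2 | alternative 1 | trans-3-hydroxy-5,7,8-trimethoxy-2-(3,4,5-trimethoxyphenyl)chroman-4-one (racemic; one enantiomer drawn) | COc1cc(cc(OC)c1OC)[C@@H]1[C@@H](O)C(=O)c2c(OC)cc(OC)c(OC)c2O1
A3 | alternative 2 | 4-[5-(benzyloxy)-4-oxo-6-(3,4,5-trimethoxyphenyl)-4H-pyran-2-yl]-3,4-dimethoxycyclobut-2-en-1-one (racemic; one enantiomer drawn) | COC1=CC(=O)[C@]1(OC)c1cc(=O)c(OCc2ccccc2)c(-c2cc(OC)c(OC)c(OC)c2)o1
A4 | alternative 2 | 3-(benzyloxy)-5-hydroxy-7,8-dimethoxy-2-(3,4,5-trimethoxyphenyl)-4H-chromen-4-one | COc1cc(-c2oc3c(OC)c(OC)cc(O)c3c(=O)c2OCc2ccccc2)cc(OC)c1OC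
A5 | alternative 3 | 1-{3,4,6-trimethoxy-2-[(3,4,5-trimethoxybenzyl)oxy]phenyl}ethenyl acetate | CC(=O)OC(=C)c1c(OC)cc(OC)c(OC)c1OCc1cc(OC)c(OC)c(OC)c1
A6 | alternative 3 | 5,7,8-trimethoxy-2-(3,4,5-trimethoxyphenyl)chroman-4-one (racemic; one enantiomer drawn) | COc1cc(cc(OC)c1OC)[C@@H]1CC(=O)c2c(OC)cc(OC)c(OC)c2O1
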